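**Retrosynthetic overview**
1. The (3S,4S)-tetrahydrofuran is traced back in one operation to the flat, achiral 3,4-bis(3,4-dimethoxybenzyl)furan: one enantioselective, dearomatising hydrogenation creates both stereocentres (trans).
2. The furan is cut at both furyl–benzyl C(sp2)–C(sp3) bonds: double Negishi coupling of 3,4-dibromofuran with a benzylic zinc reagent.
3. The zinc reagent comes from 3,4-dimethoxybenzyl chloride (veratryl chloride), a cheap vanillin/veratrole-derived aromatic.
4. Ring order: no ring is built. Both arenes and the furan are bought; the saturated oxygen ring appears last, by reduction of the furan.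

Assumption: the (S)-ligand is taken to give the (3S,4S) series; the sense is checked on the first run (chiral HPLC, optical rotation) and the (R)-ligand is used instead if it proves opposite.

Catalyst of step 3: [Ir(cod)(L)]BArF, a cationic complex of monovalent iridium, with L = (S)-8-[(di-tert-butylphosphanyl)oxy]-2-phenyl-5,6,7,8-tetrahydroquinoline and BArF = tetrakis[3,5-bis(trifluoromethyl)phenyl]borate.

**Step 1**
Reactants: 1 3,4-dimethoxybenzyl chloride
Product: 2 (3,4-dimethoxybenzyl)zinc chloride
Conditions: Zn dust (1.5 equiv), LiCl (1.5 equiv), THF, 25 °C; solution decanted from excess Zn, titrated and used directly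
Reagents that add atoms: zinc, [Zn]
Why: LiCl-promoted direct insertion of zinc metal into the benzylic C–Cl bond (Knochel-type oxidative insertion) runs at room temperature, leaves the aryl ethers untouched, and LiCl keeps the organozinc in solution so that Wurtz homocoupling stays minor.

**Step 2**
Reactants: 2 (3,4-dimethoxybenzyl)zinc chloride (2.6 equiv); 3 3,4-dibromofuran
Product: 5 3,4-bis(3,4-dimethoxybenzyl)furan, via monobenzyl bromofuran 4 (not isolated)
Conditions: Pd(OAc)2 (2 mol%), SPhos (4 mol%), THF, 25 → 50 °C
Reagents that add atoms: none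
Why: Double Negishi cross-coupling: zerovalent palladium bearing SPhos (formed in the flask from Pd(OAc)2) inserts into each furyl C–Br bond, the benzylic zinc chloride transmetalates readily and the benzyl–furyl reductive elimination has no β-hydride escape route, so monobromide 4 is driven on to 5 by the excess of 2.

**Step 3**
Reactants: 5 3,4-bis(3,4-dimethoxybenzyl)furan
Product: 7 (3S,4S)-3,4-bis(3,4-dimethoxybenzyl)tetrahydrofuran, via (S)-2,3-dihydrofuran 6 (not isolated)
Conditions: [Ir(cod)(L)]BArF (2 mol%), H2 (100 bar), CH2Cl2, 40 °C
Reagents that add atoms: none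
Why: Proposed new method: the closest known reaction type is the asymmetric hydrogenation of 3-alkylfurans and cyclic enol ethers with cationic iridium pyridine–phosphinite catalysts, and the reasoning is that the furan is reduced in two separate catalyst-controlled events through released dihydrofuran 6, that its two O–CH=C(CH2Ar) halves are mirror images so the catalyst's single enantioface preference places hydrogen on opposite ring faces at C3 and C4 and thereby gives the trans (3S,4S) product, and that an error in either event ends as the achiral, separable cis (meso) isomer rather than as the (3R,4R) enantiomer.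

**Compound list**
1 | 3,4-dimethoxybenzyl chloride (veratryl chloride) | COc1ccc(CCl)cc1OC | starting material
2 | (3,4-dimethoxybenzyl)zinc chloride (LiCl adduct in THF) | COc1ccc(C[Zn]Cl)cc1OC | intermediate
3 | 3,4-dibromofuran | Brc1cocc1Br | starting material
4 | 3-bromo-4-(3,4-dimethoxybenzyl)furan | COc1ccc(Cc2cocc2Br)cc1OC | intermediate
5 | 3,4-bis(3,4-dimethoxybenzyl)furan | COc1ccc(Cc2cocc2Cc2ccc(OC)c(OC)c2)cc1OC | intermediate
6 | (S)-3,4-bis(3,4-dimethoxybenzyl)-2,3-dihydrofuran | COc1ccc(C[C@@H]2COC=C2Cc2ccc(OC)c(OC)c2)cc1OC | intermediate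
7 | (3S,4S)-3,4-bis(3,4-dimethoxybenzyl)tetrahydrofuran | COc1ccc(C[C@@H]2COC[C@H]2Cc2ccc(OC)c(OC)c2)cc1OC | target

**Totals**
Total step count: 3 (two isolated products, 5 and 7).
Longest linear sequence: 3 steps (1 → 2 → 5 → 7).

**Steps most likely to fail, with fallbacks**

Step 3 (highest risk). The second H2 addition must place hydrogen on C4 on the same face as the C3 benzyl group of 6, against the substrate's own bias, so the cis (meso) isomer may dominate. A 3,4-disubstituted furan is also less reactive than the monosubstituted furans this catalyst class is known for. The acidic iridium hydride could in addition ionise enol ether 6 and start Friedel–Crafts chemistry on the electron-rich arenes. The trans product that does form should be of very high ee, because the (3R,4R) enantiomer needs two consecutive errors.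

Fallback, setting out from 1 and coming back to the route at 7: give up the dearomatisation and set both centres by auxiliary-controlled enolate alkylation. Succinyl chloride and lithiated (S)-4-benzyl-1,3-oxazolidin-2-one give 3,3'-succinylbis[(S)-4-benzyl-1,3-oxazolidin-2-one] F1. NaN(SiMe3)2 (THF, −78 °C) followed by 1 with catalytic Bu4NI gives the monobenzylated bis-imide F2, and a second round gives the (2S,3S)-dibenzylated bis-imide F3. Each sodium Z-enolate is attacked on the face away from the benzyl group of the auxiliary. LiBH4 (THF/H2O, 0 °C) removes both auxiliaries to give (2S,3S)-2,3-bis(3,4-dimethoxybenzyl)butane-1,4-diol F4. TsCl/pyridine (monotosylation, then intramolecular Williamson closure at a CH2 carbon, no stereocentre touched) gives 7.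

Step 2. The second coupling, next to the first benzyl group, may stall at 4, or benzyl–benzyl homocoupling may use up 2.

Fallback, setting out from 3 and coming back at 5: make the benzylic carbons by carbonyl addition instead of cross-coupling. n-BuLi (Et2O, −78 °C) and veratraldehyde convert 3 into (4-bromofuran-3-yl)(3,4-dimethoxyphenyl)methanol F5. n-BuLi (2.1 equiv, −78 °C) and veratraldehyde again give furan-3,4-diylbis[(3,4-dimethoxyphenyl)methanol] F6, a diastereomer mixture of no consequence. Et3SiH/CF3CO2H (CH2Cl2, −20 °C) removes both doubly activated benzylic hydroxyl groups by ionic hydrogenation to give 5.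

Step 1. Electron-rich benzylic chlorides are prone to Wurtz coupling to the bibenzyl during zinc insertion.

Fallback, setting out from 3 (with 1 as coupling partner) and coming back at 5: reverse the polarity of the coupling. B2pin2, PdCl2(dppf) and KOAc (dioxane, 90 °C) convert 3 into 3,4-bis(4,4,5,5-tetramethyl-1,3,2-dioxaborolan-2-yl)furan F7. This is benzylated twice with 1 under Suzuki–Miyaura conditions (Pd(OAc)2, SPhos, K3PO4, toluene/H2O, 80 °C) to give 5 without any benzylic organometallic.

**Further compounds**
F1 | step 3 | 3,3'-succinylbis[(S)-4-benzyl-1,3-oxazolidin-2-one] | O=C(CCC(=O)N1[C@@H](Cc2ccccc2)COC1=O)N1[C@@H](Cc2ccccc2)COC1=O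
F2 | step 3 | (S)-4-benzyl-3-{(2S)-4-[(S)-4-benzyl-2-oxo-1,3-oxazolidin-3-yl]-2-(3,4-dimethoxybenzyl)-4-oxobutanoyl}-1,3-oxazolidin-2-one | COc1ccc(C[C@@H](CC(=O)N2[C@@H](Cc3ccccc3)COC2=O)C(=O)N2[C@@H](Cc3ccccc3)COC2=O)cc1OC
F3 | step 3 | 3,3'-[(2S,3S)-2,3-bis(3,4-dimethoxybenzyl)succinyl]bis[(S)-4-benzyl-1,3-oxazolidin-2-one] | COc1ccc(C[C@H](C(=O)N2[C@@H](Cc3ccccc3)COC2=O)[C@@H](C(=O)N2[C@@H](Cc3ccccc3)COC2=O)Cc2ccc(OC)c(OC)c2)cc1OC
F4 | step 3 | (2S,3S)-2,3-bis(3,4-dimethoxybenzyl)butane-1,4-diol | COc1ccc(C[C@H](CO)[C@@H](CO)Cc2ccc(OC)c(OC)c2)cc1OC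
F5 | step 2 | (4-bromofuran-3-yl)(3,4-dimethoxyphenyl)methanol (racemic) | COc1ccc(C(O)c2cocc2Br)cc1OC
F6 | step 2 | furan-3,4-diylbis[(3,4-dimethoxyphenyl)methanol] (diastereomer mixture) | COc1ccc(C(O)c2cocc2C(O)c2ccc(OC)c(OC)c2)cc1OC
F7 | step 1 | 3,4-bis(4,4,5,5-tetramethyl-1,3,2-dioxaborolan-2-yl)furan | CC1(C)OB(OC1(C)C)c1cocc1B1OC(C)(C)C(C)(C)O1
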